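The constants of the steps are unknown, but the ratio of two of them can be read from the cold runs. The flasks, the readings and the questions are these:

| flask | starting material | partner | protic impurity | free catalyst | temperature | remark | time |
|---|---|---|---|---|---|---|---|
| ochre | 0.20 M | 0.24 M | 4 mM | 2.5 mM | −10 °C | run made earlier |  |
| red | 0.20 M | 0.24 M | 4 mM | 10 mM | 40 °C | run made earlier |  |
| amber | 0.40 M | 0.24 M | 4 mM | 5 mM | −10 °C | run made earlier |  |
| dawn | 0.20 M | 0.240 M | 4.00 mM | 5.0 mM | −5 °C |  | 2.0 h |
| noon | 0.20 M | 0.240 M | 4.00 mM | 5.0 mM | 85 °C |  | 2.0 h |
| midnight | 0.20 M | 0.240 M | 4.00 mM | 5.0 mM | 55 °C |  | 2.0 h |
| spring | 0.20 M | 0.240 M | 4.00 mM | 5.0 mM | 25 °C |  | 2.0 h |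

| run | time / min | target / % | starting material / % |
|---|---|---|---|
| ochre | 20.0 | 1.5 | 94.4 |
| ochre | 40.0 | 3.6 | 93.3 |
| ochre | 50.0 | 4.2 | 92.5 |
| ochre | 80.0 | 6.9 | 88.7 |
| red | 0.667 | 40.5 | 42.4 |
| red | 1.33 | 59.1 | 12.1 |
| red | 3.00 | 67.7 | 2.3 |
| red | 8.00 | 64.5 | 0.9 |
| amber | 10.0 | 1.3 | 97.0 |
| amber | 25.0 | 0.4 | 94.2 |
| amber | 50.0 | 5.6 | 91.6 |
| amber | 80.0 | 2.6 | 88.1 |

(each reading ± 1 percentage point)

- percentages count the starting material that a species holds: one side product counts as two
- steps thought possible: partner + free catalyst <-> catalyst intermediate A; catalyst intermediate B -> free catalyst + target; starting material + protic impurity -> quenched substrate; starting material + catalyst intermediate A -> catalyst intermediate B; starting material + target -> side product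

- which flask leads in amount of target, in percent of the starting material charged ("all alike" within 1.5 percentage points) (dawn / noon / midnight / spring / all alike)
- how much target is there at the end, in percent of the starting material charged: dawn
- how much target is there at the end, in percent of the starting material charged: noon
- how much target is there at the end, in percent of the starting material charged: midnight
- how much target is there at the end, in percent of the starting material charged: spring

Start with the last rows of the two cold runs, ochre and amber. By its last reading ochre has lost 9.04 starting material per catalyst and amber 9.52, but amber holds twice the starting material and twice the catalyst of ochre. Loss per catalyst and fractional loss therefore move together in this pair, which cannot tell a rate that follows the catalyst from one that follows the starting material. This reckoning assumes the first, a rate-limiting step after capture with catalyst intermediate B as resting state.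

Target is then made at a rate of turnover constant times catalyst, and the side step uses it at side constant times target times starting material. The symmetric case is the point where the two rates are equal. That target concentration, the balance level, equals the balance constant times catalyst over starting material, and the balance constant is turnover constant over side constant.

Ochre and amber have equal catalyst over starting material, so they share one balance level. Ochre's target is still climbing in its last row, and amber's column scatters too widely to show a plateau, so both columns are read as approaching that level, not as standing at it. Ochre's last two rows give 8.40 mM and 13.8 mM. Amber's give 22.4 mM and 10.4 mM, and a point of scatter weighs twice as much there. The mean of the four is 13.8 mM, which gives a balance constant, as a reading, of 1.10 M, and for columns still approaching their level this is a low estimate.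

Dawn is only slightly warmer, and taking the constant over unchanged is an assumption of this reckoning. Its level is 27.5 mM at full charge, or 13.7% of the starting material charged. With half the starting material gone the level is 27.5%. The low constant understates the level, while target lags under its level, so the two errors pull opposite ways, and this reckoning takes these two figures as its estimate for dawn's end.

The forecast gives 38% for dawn, above this bracket, with 24% for noon, 38% for midnight and 55% for spring, the leader: “Spring should lead, though these are rough estimates.”

The flasks end at 21.4% in dawn, 10.9% in noon, 41.4% in midnight and 53.3% in spring, so spring leads.

    partner + free catalyst ⇌ catalyst intermediate A (K = 153 M⁻¹, k = 3340 M⁻¹ min⁻¹, Ea = 37.0 kJ mol⁻¹, ΔH = −70.0 kJ mol⁻¹)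
    catalyst intermediate B → free catalyst + target (k = 5.83 min⁻¹, Ea = 83.0 kJ mol⁻¹)
    starting material + protic impurity → quenched substrate (k = 34.3 M⁻¹ min⁻¹, Ea = 57.0 kJ mol⁻¹)
    starting material + catalyst intermediate A → catalyst intermediate B (k = 117 M⁻¹ min⁻¹, Ea = 39.0 kJ mol⁻¹)
    starting material + target → side product (k = 1.31 M⁻¹ min⁻¹, Ea = 57.0 kJ mol⁻¹)
    (constants at 25 °C)

Dawn lies inside the bracket, and with 38.9% of its starting material left, the constant 1.10 M puts its level at 35.3%, above the target it holds. In spring at 0.0576 h, target is made 2.64 times faster than it is used up. There the half-life of starting material by capture, 0.062 h, is shorter than that of target by the side step, 0.087 h. The neighbour of spring with 0.12 M of starting material, which has more catalyst per starting material, ends at 68.7% target.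

The runs were computed with constants of no real substance, and the scatter is random.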